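## The problem

The target is an isoflavone: benzene ring A fused to 4-pyranone ring C, a 2,4-dihydroxyphenyl ring B on C3, free hydroxyls on C5 and C7, and a 2-methylbut-3-en-2-yl group on C8. It has no stereocentre, so nothing can be relayed and every difficulty is one of position. Ring A is a phloroglucinol whose three oxygens (O1, O5, O7) must be told apart, and the quaternary carbon must sit on C8, between C8a–O1 and C7–OH, not on C6. Direct C-alkylation of a phloroglucinol or of a 5,7-dihydroxyisoflavone with a prenyl electrophile gives the linear chain and mixes C6 with C8, and a tertiary benzylic carbon of this kind cannot be made by substitution at the tertiary centre. The monosubstituted alkene excludes hydrogenolytic deprotection, and with the neighbouring 7-OH it can close to a dihydrofuran under strong Brønsted or Lewis acid. The polyphenol is sensitive to oxidation, and C2 of the chromone is open to attack by hydroxide. The enabling feature is that the quaternary carbon on C8 and O1 on C8a are ortho neighbours: joined through one carbonyl carbon they form a benzofuran-2(3H)-one, in which the future quaternary carbon is the acidic lactone α-carbon and the carbonyl carbon is the future vinyl CH. The same lactone marks one of the three phloroglucinol oxygens as O1.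

## Retrosynthesis

**Deprotection.** Target 24 is traced to its tetrakis(methoxymethyl) ether 23 by cutting four O–CH2 acetal bonds. MOM is chosen over benzyl (hydrogenolysis would reduce the vinyl group) and over methyl (boron halides would attack the 7-OH/alkene pair). The forward step needs only dilute acid, which a monosubstituted alkene tolerates better than a prenyl group does.

**Ring B.** In 23 the C3–C1' bond is cut to give 3-iodochromone 19 and arylboronate 22. Against the deoxybenzoin route, this avoids an electron-rich benzylic organometallic and any Lewis-acid acylation. The coupling must leave the vinyl group and the base-sensitive C2 untouched.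

**Ring C.** In 19 the O1–C2 and C2–C3 bonds are cut, giving 2-hydroxyacetophenone 17. The forward reaction passes through enaminone 18, whose electrophilic iodination triggers the closure. Only the phenol next to the quaternary carbon is free in 17, so ring C can close only to the 8-substituted chromone.

**The C4 carbon.** Ketone 17 is cut at C4–C4a back to phenol 13, by way of alcohol 16 and salicylaldehyde 15. In 13 the ortho carbon (future C4a) and the para carbon (future C6) are both open, so a Friedel–Crafts acylation or a directed lithiation would not choose between them. Lewis acids would also strip the MOM groups. A magnesium-phenoxide-directed formylation reaches only the ortho carbon. The methyl carbon then comes from a Grignard addition, followed by a neutral benzylic oxidation.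

**The vinyl group and O1.** Phenol 13 is traced to lactol 10 by cutting the C=CH2 bond (Wittig reaction with the ylide from phosphonium salt 11), and 10 to lactone 9 by partial reduction. This reconnects O1 to the carbon that becomes the internal vinyl CH. The precursor 9 has no alkene, no free phenol and no open-chain aldehyde.

**The quaternary carbon (key cut).** In 9 both C–CH3 bonds are cut, giving lactone 6 and two molecules of iodomethane 7. Two SN2 methylations replace an allylic alkylation, so no linear/branched question arises. The tether fixes the new carbon next to the oxygen that becomes O1. The forward reaction needs C- rather than O-methylation of an aromatic enolate.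

**The lactone.** Compound 6 is traced through dihydroxy lactone 5 and hydroxy lactone 4 to phloroglucinol 1 and glyoxylic acid 2. Because 1 is threefold symmetric, any ring carbon and either flanking hydroxyl give the same lactone. Lactonisation thus turns a symmetric triol into a compound with one marked oxygen.

**Ring B piece.** Boronate 22 comes from bromide 21 by borylation, and 21 from 4-bromoresorcinol 20 by MOM protection.

## Roads not taken

**Alternative 1: benzannulation around the quaternary carbon.**
- Cut: ring A is disconnected at C8–C8a and C6–C7.
- Key step: heating 3-ethoxycyclobut-2-en-1-one A2 with the siloxyalkyne A3 (vinylketene, [2+2], ring opening, 6π closure) gives 5-ethoxy-2-(2-methylbut-3-en-2-yl)-3-[(triisopropylsilyl)oxy]phenol A1.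
- Merits: the quaternary carbon arrives ready-made in an acyclic piece. The three oxygens are differentiated by construction (free OH next to the quaternary carbon, silyl on the future O7, ethyl on the future O5). The route is convergent.
- Weak points: the tert-alkyl group on the alkyne slows the [2+2] step. Neither A2 nor A3 is a commodity, and A3 needs an ynolate synthesis. The C5 ethyl ether must finally be cleaved by a boron or aluminium Lewis acid beside the 7-OH/alkene pair, the situation the target tolerates least. The phenol A1 still needs the same ortho-selective introduction of C4 and the same ring C work.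
- Comparison: it equals the chosen plan in oxygen differentiation and is more convergent. The chosen plan answers with commodity starting materials, one protecting group removed by mild acid, and a quaternary carbon made by two simple SN2 reactions.

**Alternative 2: anodic enaminone–arene coupling.**
- Cut: C3–C1' and O1–C2 in one operation.
- Key step: anodic oxidation of enaminone 18 in the presence of 1,3-bis(methoxymethoxy)benzene A5 would give the protected isoflavone A4 (the same structure as 23).
- Merits: no iodine, no boron and no palladium. Steps 11 and 12 fall away and steps 10 and 13 merge, so the endgame is about three steps shorter.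
- Weak points: it addresses neither the quaternary carbon nor the choice of O1, and needs 18, hence steps 1 to 9, unchanged. The free phenol and electron-rich ring A of 18, and A5 itself, are oxidised at potentials close to that of the enaminone. The coupling site on A5 (C4 against C2) is not fixed by a bond already present. This coupling is not established on such substrates.
- Comparison: if it worked it would be shorter and cleaner. The chosen plan sets against it a cross-coupling whose site is fixed by the C–I and C–B bonds. The two are compatible, and this road could later replace steps 10 to 13.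

**Alternative 3: ortho-quinone methide relay.**
- Cut: the C–methyl and C–vinyl bonds of the quaternary carbon.
- Key step: a methyl Grignard reagent adds to the aryl ketone A7 (tert-butyl 2-acetyl-3,5-bis(methoxymethoxy)phenyl carbonate). The carbonate shifts to the new alkoxide and is expelled to give the quinone methide A8, and a vinyl Grignard reagent adds 1,4 to give phenol A6 (the same structure as 13).
- Merits: A7 is two steps from a commercial acetophenone, so A6 is reached in three steps where the chosen plan needs six. The chelated ortho hydroxyl of that acetophenone already marks O1.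
- Weak points: A8 carries two methyl groups on its exocyclic carbon and can tautomerise by a 1,5-hydrogen shift to the 2-isopropenylphenol. The Grignard reagents are bases as well as nucleophiles. The 1,4-addition must build a quaternary centre on a quinone methide made less electrophilic by two donor oxygens.
- Comparison: this road is clearly shorter to the same phenol. The chosen plan sets against that the certainty of its C–C bond formation: two SN2 reactions on iodomethane with no elimination pathway.

Key step: step 4

Remark on the chemistry: compounds 3, 4, 8, 10 and 16 each carry one stereocentre, are formed and used as racemates, and lose that centre before the target, which has none. Glyoxylic acid 2 is used as its commercial monohydrate.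

## Route

Step 1
Reactants: 1 phloroglucinol (benzene-1,3,5-triol); 2 glyoxylic acid (oxoacetic acid, as monohydrate)
Product: 4 3,4,6-trihydroxy-1-benzofuran-2(3H)-one (racemic), via 2,4,6-trihydroxymandelic acid 3 (not isolated)
Conditions: NaOH (2 equiv), H2O, 0 °C to rt, N2; then aq. HCl to pH 1, 50 °C
Reagents that add atoms: none
Why: Hydroxyalkylation of the phenoxide by glyoxylate (the reaction type used for hydroxymandelic acids) followed by acid lactonisation of the ortho-hydroxy acid; the symmetry of 1 makes all ring carbons and both flanking hydroxyls equivalent, and cold alkaline medium should keep the benzylic hydroxyl from ionising toward a second arylation.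

Step 2
Reactants: 4 3,4,6-trihydroxy-1-benzofuran-2(3H)-one
Product: 5 4,6-dihydroxy-1-benzofuran-2(3H)-one
Conditions: H2 (1 atm), Pd/C (10 %), AcOH, cat. H2SO4, 50 °C
Reagents that add atoms: none
Why: Benzylic C–O hydrogenolysis of a mandelic acid derivative to the arylacetic acid derivative, made easier by the three donor oxygens; the aryl lactone is stable in acetic acid.

Step 3
Reactants: 5 4,6-dihydroxy-1-benzofuran-2(3H)-one
Product: 6 4,6-bis(methoxymethoxy)-1-benzofuran-2(3H)-one
Conditions: MOMCl (2.4 equiv), i-Pr2NEt (3 equiv), CH2Cl2, 0 °C to rt; aq. NaH2PO4 wash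
Reagents that add atoms: chloromethyl methyl ether, COCCl
Why: Williamson-type O-alkylation of the two phenols by a hindered amine base that should deprotonate the O–H far faster than the lactone C–H; any enol MOM ether formed at the lactone should hydrolyse back in the acidic wash.

Step 4
Reactants: 6 4,6-bis(methoxymethoxy)-1-benzofuran-2(3H)-one; 7 iodomethane
Product: 9 4,6-bis(methoxymethoxy)-3,3-dimethyl-1-benzofuran-2(3H)-one, via 3-methyl lactone 8 (not isolated)
Conditions: MeI (5 equiv), K2CO3 (3 equiv, dried), DMF, 0 °C to rt, argon
Reagents that add atoms: iodomethane (second equivalent), CI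
Why: K2CO3 removes the C3 proton of 6 because the conjugate base is an aromatic 2-oxidobenzofuran; this ambident anion attacks iodomethane 7 through C3 in an SN2 reaction and regains the lactone carbonyl, and the monomethyl lactone 8 repeats the sequence with a second molecule of iodomethane to give the quaternary carbon of 9. The closest known reaction type is the C3 dialkylation of benzofuran-2(3H)-ones and oxindoles with alkyl halides under carbonate or hydride bases. No ring closes and no stereocentre remains, since the racemic centre of 8 becomes achiral in 9. The selectivity needed is C- over O-methylation, which the soft iodide electrophile, the large coefficient on C3 and the regained C=O bond should secure. Complete dialkylation is secured by excess MeI, because 8 is about as acidic as 6. Dry, oxygen-free conditions are needed because hydroxide would open the aryl lactone and the electron-rich enolate is prone to autoxidation at C3. The MOM ethers are inert to base and the C4 ether beside C3 is small enough not to block the second methylation.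

Step 5
Reactants: 9 4,6-bis(methoxymethoxy)-3,3-dimethyl-1-benzofuran-2(3H)-one
Product: 10 4,6-bis(methoxymethoxy)-3,3-dimethyl-2,3-dihydro-1-benzofuran-2-ol (racemic lactol)
Conditions: i-Bu2AlH (1.2 equiv), CH2Cl2, –78 °C; aq. potassium sodium tartrate
Reagents that add atoms: none
Why: Partial reduction of a lactone to the lactol; the aluminium hemiacetal should persist at –78 °C and the neopentyl-type carbonyl carbon is shielded against a second hydride.

Step 6
Reactants: 10 4,6-bis(methoxymethoxy)-3,3-dimethyl-2,3-dihydro-1-benzofuran-2-ol; 11 methyltriphenylphosphonium bromide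
Product: 13 3,5-bis(methoxymethoxy)-2-(2-methylbut-3-en-2-yl)phenol, via hydroxy aldehyde 12 (not isolated)
Conditions: Ph3PCH3Br (3.5 equiv), KOtBu (3.3 equiv), THF, 0 °C to 50 °C
Reagents that add atoms: none
Why: Wittig methylenation of a lactol through its ring-opened phenoxide aldehyde 12, a standard way to ortho-(1,1-dimethylallyl)phenols; the aldehyde has no α-hydrogen, so excess ylide cannot enolise it, and the step releases the phenol that becomes O1.

Step 7
Reactants: 13 3,5-bis(methoxymethoxy)-2-(2-methylbut-3-en-2-yl)phenol
Product: 15 2-hydroxy-4,6-bis(methoxymethoxy)-3-(2-methylbut-3-en-2-yl)benzaldehyde, via salicyl alcohol 14 (not isolated)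
Conditions: MgCl2 (2 equiv), Et3N (4 equiv), (CH2O)n (6 equiv), MeCN, reflux
Reagents that add atoms: paraformaldehyde (as formaldehyde), C=O
Why: Casnati–Skattebøl ortho-formylation: the magnesium phenoxide delivers formaldehyde to the only free ortho carbon through a six-membered chelate and a second formaldehyde oxidises the hydroxymethyl intermediate 14 by hydride transfer; the open para C–H lies outside the chelate, and MOM ethers and the alkene are inert to this base-mediated medium.

Step 8
Reactants: 15 2-hydroxy-4,6-bis(methoxymethoxy)-3-(2-methylbut-3-en-2-yl)benzaldehyde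
Product: 16 2-(1-hydroxyethyl)-3,5-bis(methoxymethoxy)-6-(2-methylbut-3-en-2-yl)phenol (racemic)
Conditions: MeMgBr (3 equiv), THF, –40 °C to 0 °C; pH 7 phosphate buffer; crude used at once
Reagents that add atoms: methylmagnesium bromide, C[Mg]Br
Why: Grignard addition to a salicylaldehyde with one equivalent consumed by the phenol; the new stereocentre is formed racemic and removed in step 9, and neutral work-up is chosen because the electron-rich ortho-hydroxybenzylic alcohol would lose water under acid.

Step 9
Reactants: 16 2-(1-hydroxyethyl)-3,5-bis(methoxymethoxy)-6-(2-methylbut-3-en-2-yl)phenol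
Product: 17 1-[2-hydroxy-4,6-bis(methoxymethoxy)-3-(2-methylbut-3-en-2-yl)phenyl]ethan-1-one
Conditions: activated MnO2 (15 equiv), CH2Cl2, rt
Reagents that add atoms: none
Why: Heterogeneous oxidation of a benzylic alcohol by MnO2 under neutral conditions, which leaves the alkene, the MOM acetals and the phenol (hydrogen-bonded to the new ketone) alone.

Step 10
Reactants: 17 1-[2-hydroxy-4,6-bis(methoxymethoxy)-3-(2-methylbut-3-en-2-yl)phenyl]ethan-1-one
Product: 19 3-iodo-5,7-bis(methoxymethoxy)-8-(2-methylbut-3-en-2-yl)-4H-chromen-4-one, via enaminone 18 (not isolated)
Conditions: Me2NCH(OMe)2 (3 equiv), DMF, 90 °C; evaporate; then I2 (1.1 equiv), CHCl3, 0 °C to rt; aq. Na2S2O3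
Reagents that add atoms: N,N-dimethylformamide dimethyl acetal, COC(OC)N(C)C; iodine, II
Why: Condensation of the methyl ketone with the amide acetal gives the enaminone, whose α-carbon is iodinated; the phenol then adds to the iminium carbon and dimethylamine is lost, the standard route to 3-iodochromones. With one equivalent of iodine the push-pull alkene should react far faster than the monosubstituted vinyl group, and the only free phenol is tied up by hydrogen bonding and then by ring closure, so 8-substitution is the only outcome.

Step 11
Reactants: 20 4-bromobenzene-1,3-diol (4-bromoresorcinol)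
Product: 21 1-bromo-2,4-bis(methoxymethoxy)benzene
Conditions: MOMCl (2.5 equiv), i-Pr2NEt (3 equiv), CH2Cl2, 0 °C to rt
Reagents that add atoms: chloromethyl methyl ether, COCCl
Why: Routine Williamson-type MOM protection of two phenols.

Step 12
Reactants: 21 1-bromo-2,4-bis(methoxymethoxy)benzene
Product: 22 2-[2,4-bis(methoxymethoxy)phenyl]-4,4,5,5-tetramethyl-1,3,2-dioxaborolane
Conditions: B2pin2 (1.2 equiv), Pd(dppf)Cl2 (3 mol %), KOAc (3 equiv), 1,4-dioxane, 90 °C
Reagents that add atoms: bis(pinacolato)diboron, CC1(C)OB(OC1(C)C)B1OC(C)(C)C(C)(C)O1
Why: Miyaura borylation of an aryl bromide; the pinacol ester is chosen because it resists protodeboronation better than the free 2,4-dioxygenated boronic acid.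

Step 13
Reactants: 19 3-iodo-5,7-bis(methoxymethoxy)-8-(2-methylbut-3-en-2-yl)-4H-chromen-4-one; 22 2-[2,4-bis(methoxymethoxy)phenyl]-4,4,5,5-tetramethyl-1,3,2-dioxaborolane
Product: 23 3-[2,4-bis(methoxymethoxy)phenyl]-5,7-bis(methoxymethoxy)-8-(2-methylbut-3-en-2-yl)-4H-chromen-4-one
Conditions: Pd(dppf)Cl2 (5 mol %), Na2CO3 (2 M aq., 3 equiv), DME, 80 °C
Reagents that add atoms: none
Why: Suzuki–Miyaura coupling of a 3-iodochromone with an arylboronate, the standard isoflavone assembly; oxidative addition of zerovalent palladium into the vinylogous acyl C–I bond is fast, transmetalation should outrun any Heck reaction at the hindered vinyl group, and carbonate is mild enough to spare C2.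

Step 14
Reactants: 23 3-[2,4-bis(methoxymethoxy)phenyl]-5,7-bis(methoxymethoxy)-8-(2-methylbut-3-en-2-yl)-4H-chromen-4-one
Product: 24 3-(2,4-dihydroxyphenyl)-5,7-dihydroxy-8-(2-methylbut-3-en-2-yl)-4H-chromen-4-one (target)
Conditions: HCl (3 M aq.)/MeOH 1:4, 45 °C
Reagents that add atoms: none
Why: Acid-catalysed solvolysis of four aryl MOM acetals; the monosubstituted alkene would have to be protonated to a secondary cation beside a quaternary carbon, so it should be less prone to cyclisation with the 7-OH than the prenyl groups that survive such conditions.

## Compound list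

1 | phloroglucinol (benzene-1,3,5-triol) | Oc1cc(O)cc(O)c1 | starting material
2 | glyoxylic acid (oxoacetic acid) | O=CC(=O)O | starting material
3 | hydroxy(2,4,6-trihydroxyphenyl)acetic acid (racemic) | OC(C(=O)O)c1c(O)cc(O)cc1O | intermediate
4 | 3,4,6-trihydroxy-1-benzofuran-2(3H)-one (racemic) | O=C1Oc2cc(O)cc(O)c2C1O | intermediate
5 | 4,6-dihydroxy-1-benzofuran-2(3H)-one | O=C1Cc2c(O)cc(O)cc2O1 | intermediate
6 | 4,6-bis(methoxymethoxy)-1-benzofuran-2(3H)-one | O=C1Cc2c(OCOC)cc(OCOC)cc2O1 | intermediate
7 | iodomethane | CI | starting material
8 | 4,6-bis(methoxymethoxy)-3-methyl-1-benzofuran-2(3H)-one (racemic) | CC1C(=O)Oc2cc(OCOC)cc(OCOC)c21 | intermediate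
9 | 4,6-bis(methoxymethoxy)-3,3-dimethyl-1-benzofuran-2(3H)-one | CC1(C)C(=O)Oc2cc(OCOC)cc(OCOC)c21 | intermediate
10 | 4,6-bis(methoxymethoxy)-3,3-dimethyl-2,3-dihydro-1-benzofuran-2-ol (racemic) | CC1(C)C(O)Oc2cc(OCOC)cc(OCOC)c21 | intermediate
11 | methyltriphenylphosphonium bromide | C[P+](c1ccccc1)(c1ccccc1)c1ccccc1.[Br-] | starting material
12 | 2-[2-hydroxy-4,6-bis(methoxymethoxy)phenyl]-2-methylpropanal | CC(C)(C=O)c1c(O)cc(OCOC)cc1OCOC | intermediate
13 | 3,5-bis(methoxymethoxy)-2-(2-methylbut-3-en-2-yl)phenol | C=CC(C)(C)c1c(O)cc(OCOC)cc1OCOC | intermediate
14 | 2-(hydroxymethyl)-3,5-bis(methoxymethoxy)-6-(2-methylbut-3-en-2-yl)phenol | C=CC(C)(C)c1c(O)c(CO)c(OCOC)cc1OCOC | intermediate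
15 | 2-hydroxy-4,6-bis(methoxymethoxy)-3-(2-methylbut-3-en-2-yl)benzaldehyde | C=CC(C)(C)c1c(O)c(C=O)c(OCOC)cc1OCOC | intermediate
16 | 2-(1-hydroxyethyl)-3,5-bis(methoxymethoxy)-6-(2-methylbut-3-en-2-yl)phenol (racemic) | C=CC(C)(C)c1c(O)c(C(C)O)c(OCOC)cc1OCOC | intermediate
17 | 1-[2-hydroxy-4,6-bis(methoxymethoxy)-3-(2-methylbut-3-en-2-yl)phenyl]ethan-1-one | C=CC(C)(C)c1c(O)c(C(C)=O)c(OCOC)cc1OCOC | intermediate
18 | (2E)-3-(dimethylamino)-1-[2-hydroxy-4,6-bis(methoxymethoxy)-3-(2-methylbut-3-en-2-yl)phenyl]prop-2-en-1-one | C=CC(C)(C)c1c(O)c(C(=O)/C=C/N(C)C)c(OCOC)cc1OCOC | intermediate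
19 | 3-iodo-5,7-bis(methoxymethoxy)-8-(2-methylbut-3-en-2-yl)-4H-chromen-4-one | C=CC(C)(C)c1c(OCOC)cc(OCOC)c2c(=O)c(I)coc12 | intermediate
20 | 4-bromobenzene-1,3-diol | Oc1ccc(Br)c(O)c1 | starting material
21 | 1-bromo-2,4-bis(methoxymethoxy)benzene | COCOc1ccc(Br)c(OCOC)c1 | intermediate
22 | 2-[2,4-bis(methoxymethoxy)phenyl]-4,4,5,5-tetramethyl-1,3,2-dioxaborolane | COCOc1ccc(B2OC(C)(C)C(C)(C)O2)c(OCOC)c1 | intermediate
23 | 3-[2,4-bis(methoxymethoxy)phenyl]-5,7-bis(methoxymethoxy)-8-(2-methylbut-3-en-2-yl)-4H-chromen-4-one | C=CC(C)(C)c1c(OCOC)cc(OCOC)c2c(=O)c(-c3ccc(OCOC)cc3OCOC)coc12 | intermediate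
24 | 3-(2,4-dihydroxyphenyl)-5,7-dihydroxy-8-(2-methylbut-3-en-2-yl)-4H-chromen-4-one | C=CC(C)(C)c1c(O)cc(O)c2c(=O)c(-c3ccc(O)cc3O)coc12 | target

## Step count and least certain steps

Total: 14 steps. The longest linear sequence is 12 steps (steps 1 to 10, 13 and 14, from phloroglucinol). The ring B branch is 2 steps (11 and 12) and joins at step 13.

**Step 4 (key step).** The likeliest failure is O-methylation of the ambident enolate to 2-methoxybenzofurans. The second is opening of the aryl lactone by traces of hydroxide, followed by methylation of the freed phenoxide. The fallback keeps the same two C–methyl bonds but makes them on an open-chain ester enolate, which can only C-alkylate. It sets out from 6. K2CO3 in MeOH opens the lactone to methyl [2-hydroxy-4,6-bis(methoxymethoxy)phenyl]acetate F1, and BnBr in the same medium gives methyl [2-(benzyloxy)-4,6-bis(methoxymethoxy)phenyl]acetate F2. Two cycles of KN(SiMe3)2 and MeI in THF give methyl 2-[2-(benzyloxy)-4,6-bis(methoxymethoxy)phenyl]-2-methylpropanoate F3. Hydrogenolysis (H2, Pd/C, EtOAc) is allowed here because no alkene is yet present. It frees methyl 2-[2-hydroxy-4,6-bis(methoxymethoxy)phenyl]-2-methylpropanoate F4, which should close on warming in toluene, helped by the geminal methyl groups. The fallback returns to the route at 9.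

**Step 1.** The likeliest failure is attack of a second phloroglucinol on the ionisable benzylic carbon, or a second hydroxyalkylation of the same ring; both follow from the very high nucleophilicity of 1. The fallback replaces hydroxyalkylation by acylation, which stops after one substitution because the acyl group deactivates the ring. It sets out from 1. Friedel–Crafts acylation with ethyl chlorooxoacetate (AlCl3, CH2Cl2/PhNO2) gives ethyl oxo(2,4,6-trihydroxyphenyl)acetate F5. NaBH4 in EtOH at 0 °C reduces the keto group to ethyl hydroxy(2,4,6-trihydroxyphenyl)acetate F6, which lactonises on acidification. The fallback returns at 4.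

**Step 3.** The likeliest failure is deprotonation of the acidic lactone C3–H by the amine, leading to C-alkylation by MOMCl, or acyl transfer from the aryl lactone to a phenoxide of another molecule. The fallback changes the mechanism from base-mediated alkylation to acid-catalysed acetal exchange, in which neither enolate nor phenoxide forms: CH2(OMe)2 and P2O5 in CHCl3 at rt. It sets out from 5 and returns at 6 directly, and it makes no new compound (F0).

**Step 5.** The likeliest failure is collapse of the aluminium hemiacetal with loss of the phenoxide, followed by a second hydride addition (over-reduction). The fallback accepts full reduction and re-oxidises. It sets out from 9. LiAlH4 in THF at 0 °C gives 2-(1-hydroxy-2-methylpropan-2-yl)-3,5-bis(methoxymethoxy)phenol F7. Parikh–Doering oxidation (SO3·pyridine, DMSO, Et3N) of the primary alcohol gives hydroxy aldehyde 12, which closes to the lactol. The fallback returns at 10.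

**Step 7.** The likeliest failures are hydroxymethylation and diarylmethane formation at the electron-rich para C–H between the two MOM ethers, or slow chelate formation beside the quaternary carbon. The fallback ties the phenol oxygen covalently to the incoming carbon. It sets out from 13. PhB(OH)2, (CH2O)n and catalytic propionic acid in refluxing toluene with water removal give 5,7-bis(methoxymethoxy)-8-(2-methylbut-3-en-2-yl)-2-phenyl-4H-1,3,2-benzodioxaborinine F8. Transesterification with propane-1,3-diol releases salicyl alcohol 14, this time isolated, and MnO2 in CH2Cl2 oxidises it. The fallback returns at 15.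

**Step 14.** The likeliest failure is acid-promoted addition of the freed 7-OH across the vinyl group, or incomplete cleavage of the less activated acetals if the acid is kept mild. The fallback replaces Brønsted-acid solvolysis by Lewis-acid-assisted transfer of the methoxymethyl group to a thiol in an aprotic medium: ZnBr2 and n-PrSH in CH2Cl2 at 0 °C. No acid able to protonate the alkene is present. It sets out from 23 and returns at 24 directly, and it makes no new compound (F0).

Further compounds
F1 | step 4 | methyl [2-hydroxy-4,6-bis(methoxymethoxy)phenyl]acetate | COC(=O)Cc1c(O)cc(OCOC)cc1OCOC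
F2 | step 4 | methyl [2-(benzyloxy)-4,6-bis(methoxymethoxy)phenyl]acetate | COC(=O)Cc1c(OCc2ccccc2)cc(OCOC)cc1OCOC
F3 | step 4 | methyl 2-[2-(benzyloxy)-4,6-bis(methoxymethoxy)phenyl]-2-methylpropanoate | COC(=O)C(C)(C)c1c(OCc2ccccc2)cc(OCOC)cc1OCOC
F4 | step 4 | methyl 2-[2-hydroxy-4,6-bis(methoxymethoxy)phenyl]-2-methylpropanoate | COC(=O)C(C)(C)c1c(O)cc(OCOC)cc1OCOC
F5 | step 1 | ethyl oxo(2,4,6-trihydroxyphenyl)acetate | CCOC(=O)C(=O)c1c(O)cc(O)cc1O
F6 | step 1 | ethyl hydroxy(2,4,6-trihydroxyphenyl)acetate (racemic) | CCOC(=O)C(O)c1c(O)cc(O)cc1O
F0 | step 3 | none | none
F7 | step 5 | 2-(1-hydroxy-2-methylpropan-2-yl)-3,5-bis(methoxymethoxy)phenol | CC(C)(CO)c1c(O)cc(OCOC)cc1OCOC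
F8 | step 7 | 5,7-bis(methoxymethoxy)-8-(2-methylbut-3-en-2-yl)-2-phenyl-4H-1,3,2-benzodioxaborinine | C=CC(C)(C)c1c(OCOC)cc(OCOC)c2c1OB(c1ccccc1)OC2
F0 | step 14 | none | none
A1 | alternative 1 | 5-ethoxy-2-(2-methylbut-3-en-2-yl)-3-[(triisopropylsilyl)oxy]phenol | C=CC(C)(C)c1c(O)cc(OCC)cc1O[Si](C(C)C)(C(C)C)C(C)C
A2 | alternative 1 | 3-ethoxycyclobut-2-en-1-one | CCOC1=CC(=O)C1
A3 | alternative 1 | [(3,3-dimethylpent-4-en-1-yn-1-yl)oxy]tri(propan-2-yl)silane | C=CC(C)(C)C#CO[Si](C(C)C)(C(C)C)C(C)C
A4 | alternative 2 | 3-[2,4-bis(methoxymethoxy)phenyl]-5,7-bis(methoxymethoxy)-8-(2-methylbut-3-en-2-yl)-4H-chromen-4-one | C=CC(C)(C)c1c(OCOC)cc(OCOC)c2c(=O)c(-c3ccc(OCOC)cc3OCOC)coc12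
A5 | alternative 2 | 1,3-bis(methoxymethoxy)benzene | COCOc1cccc(OCOC)c1
A6 | alternative 3 | 3,5-bis(methoxymethoxy)-2-(2-methylbut-3-en-2-yl)phenol | C=CC(C)(C)c1c(O)cc(OCOC)cc1OCOC
A7 | alternative 3 | tert-butyl 2-acetyl-3,5-bis(methoxymethoxy)phenyl carbonate | CC(=O)c1c(OC(=O)OC(C)(C)C)cc(OCOC)cc1OCOC
A8 | alternative 3 | 3,5-bis(methoxymethoxy)-6-(propan-2-ylidene)cyclohexa-2,4-dien-1-one | CC(C)=C1C(=O)C=C(OCOC)C=C1OCOC
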